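Remark: flavone numbering is used throughout (O1 and C2–C8a for rings C and A, C1'–C6' for ring B). Compounds 1, 3, 8 and 9 and the reagents on the Conditions lines are taken to be commercial.

## The problem

Target 16, 5,6-dihydroxy-2-(4-hydroxy-2,5-dimethoxyphenyl)-7-methoxy-4H-chromen-4-one, is a flavone. Benzene ring A is fused to the 4-pyranone ring C through C4a–C8a, and ring B is attached to C2 by the single C2–C1' bond. There is no stereocentre, so nothing has to be relayed or controlled in space, and the whole difficulty is regiochemical. Six oxygens sit on the two benzene rings: three free phenols (C5, C6, C4') and three methyl ethers (C7, C2', C5'). In each ring a free hydroxyl stands next to a methoxy group (C6/C7 and C4'/C5'), so neighbouring oxygens must be told apart twice. In ring A the three oxygens are contiguous and differ only in their surroundings: O5 is peri to the C4 carbonyl, O6 is flanked on both sides, and O7 has one free flank. The 5,6-dihydroxy unit is an electron-rich catechol that air oxidises to the ortho-quinone once base is present, and ring C opens when hydroxide or alkoxide attacks C2, so the free phenols should appear last and under acid. The enabling feature is ring B itself. O2' and O5' are para, C1' lies beside C2', O4' lies beside C5', and C3' and C6' carry hydrogen. This is the 4-alkoxyphenol that a chromium alkoxy(alkenyl)carbene (carbene carbon as C5', alkene as C4'/C3'), one CO ligand (C2') and a terminal alkyne (C6', C1') assemble.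

## Retrosynthesis

**16 to 15.** The last disconnection is of three oxygen–alkyl bonds, O5–CH3, O6–CH3 and O4'–C(CH3)3, leading back to the fully etherified flavone 15. Keeping every phenol masked to the end protects the oxidisable 5,6-dihydroxy unit. The neighbouring choice, carrying O5 and O6 under benzyl or acetal groups from the start, would need an unsymmetrical ring A phenol whose acylation has no regiochemical bias, and would add three to four steps. The forward step asks a Lewis acid to remove the carbonyl-chelated C5 methyl, the doubly flanked C6 methyl and the tert-butyl group, and to leave the C7, C2' and C5' methyl ethers. An aluminium bromide in a nitrile solvent is specified because the chloride is expected to stop after C5. The C7 methoxy beside aluminium-bound O6 is in the same situation as the C5' methoxy beside O4', so conditions that give the ring A pattern should also spare ring B.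

**15 to 14.** Cutting O2'–CH3 gives phenol 14. O2' is the one ring B oxygen that the key step delivers unprotected, so its methylation needs no selectivity. The skeleton is unchanged, but 14 is the direct benzannulation product.

**14 to 12 and 7 (key disconnection).** Ring B is taken apart completely. C5'–C6', C1'–C2' and C2'–C3' are cut, and C2' with its oxygen returns to a carbonyl ligand. This gives carbene complex 12 (C5', C4', C3' with the O5' and O4' substituents) and ethynylchromone 7 (C6', C1' and rings A and C). The neighbouring cuts are C2–C1' by cross-coupling, or ring C by acylation and cyclodehydration of a ring B acid. Both presuppose a ready-made benzene with three differently protected oxygens in the 2,4,5 relationship. Here that ring is created with each oxygen already marked by its origin: free at C2', tert-butyl at C4', methyl at C5'. The forward reaction must place the chromonyl-bearing carbon next to the CO-derived carbon, must follow the CO-insertion path and not five-membered-ring or furan formation, and must tolerate an alkyne made electron-poor by conjugation with the pyranone.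

**12 to 8 and 9.** Carbene 12 is cut between the carbene carbon and the vinyl carbon, and at O–CH3. The carbene carbon and its oxygen come from a CO ligand of 9, and the two-carbon unit from vinyl ether 8 through its α-lithio derivative 10 and acylchromate 11. A tert-butyl ether is preferred to an ethyl or methyl ether on 8 because only a tertiary ether can later be distinguished from the permanent methyl ethers. It also survives organolithium, base and the benzannulation temperature.

**7 to 6.** The alkyne is traced to aldehyde 6 by removing the terminal carbon (the future C6'). Alkynylation of a C2 halide or sulfonate is not practical, because the 2-oxygenated chromone exists as the coumarin tautomer. One-carbon homologation of an aldehyde is therefore the entry. The forward step must avoid alcohols and alkoxides, which add to C2 of the pyranone and to the conjugated alkyne. A lithiated silyl diazomethane at low temperature meets this; an alcoholic carbonate protocol would not.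

**6 to 4, then to 2 and 3.** Ring C is opened at O1–C2 (cyclodehydration) and the chain at C2–C3 (Claisen condensation), giving diketone 4 and then ketone 2 and ester 3. Ester 3 brings C2 and the formyl carbon at the aldehyde oxidation level, masked as an acetal. An oxalate-based route would give an ester that must be reduced and re-oxidised beside a hydride-sensitive pyranone, two steps more. The forward steps need a dianion condensation at a hindered, doubly ortho-substituted acetyl group, and an acid treatment that closes the ring and hydrolyses the acetal (through 5) without touching aryl methyl ethers.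

**2 to 1.** Cutting the aryl–acetyl bond (C4a–C4) gives phenol 1. All three ring A oxygens are present and the two positions ortho to the hydroxyl are equivalent, so acetylation can give only one ketone.

## Roads not taken

**Alternative 1:** Ring A would be cut at C8–C8a and C5–C4a. C5 to C8 then come from the squarate-derived chlorocyclobutenone A3, and the remainder from the 6-stannylated 2-aryl-4-pyranone A2.

- Forward key step: a palladium-catalysed Stille-type coupling joins C8 to C8a. On heating, the cyclobutenone opens to a dienylketene, which closes C5–C4a by six-electron electrocyclisation and tautomerises to phenol A1.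
- Merits: the ring A oxygen pattern is fixed by the squarate, and O5 arrives free and chelated, so one of the ring A differentiations is solved by the step itself. The mechanism leaves no regiochemical ambiguity. In these respects it is better than the chosen plan.
- Weak points: A2 needs the fully differentiated ring B arene made beforehand by stepwise aromatic chemistry, then pyranone construction and stannylation at a position prone to nucleophilic attack. A3 is a sensitive, multi-step reagent. A1 still carries methyl groups on both O6 and O7, so the C6/C7 distinction of the chosen endgame remains.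
- Comparison: both routes use a toxic metal stoichiometrically (tin there, chromium here). The chosen plan sets against the free O5 of A1 a one-step ring A from a symmetrical commercial phenol and a ring B whose three oxygens are differentiated as the ring forms. Its overall count should be clearly lower.

**Alternative 2:** Ring C would be cut at O1–C8a, C4–C4a and O1–C2, giving aryne precursor A5 (an ortho-silyl aryl triflate) and arylpropiolic acid A6.

- Forward key step: fluoride releases the aryne from A5. The carboxylate oxygen of A6 adds at the aryne carbon remote from the flanking methoxy (C8a). The aryl anion at C4a captures the acyl carbon, and the freed phenoxide closes onto the ynone to give A4.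
- Merits: it is the most convergent of the four plans, with all three ring C bonds made in one metal-free operation. The known preference of 3-alkoxyarynes points to the correct regiochemistry. The benzyl ether of A4 is removed by hydrogenolysis without a carbocation, slightly cleaner than a tert-butyl ether. No chromium is needed.
- Weak points: A5 takes about four steps from the same phenol 1. A6 again requires a prefabricated ring B with three different oxygen substituents. Arylpropiolic acids decarboxylate easily. Simple O-arylation without acyl transfer, and five-membered (aurone) closure, compete with the desired cascade. The anion at C4a is hindered by the C5 methoxy.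
- Comparison: A4 is the benzyl analogue of 15, so the selective 5,6-demethylation is unchanged. Against the greater convergence, the chosen plan sets a shorter fragment synthesis and a key reaction class with a long record.

**Alternative 3:** Only O1–C8a would be cut, at a ring A carbon that bears hydrogen, giving diketone A8.

- Forward key step: two-electron anodic oxidation of the ring A phenol in a fluorinated alcohol gives a phenoxenium ion. The enol oxygen traps it at the carbon para to the hydroxyl, giving the 6-hydroxyflavone A7.
- Merits: no leaving group and no metal are needed. More importantly, A7 has O6 free and O5 as the only methyl ether that must go, and the peri-chelated C5 ether is the most reliably cleaved in flavone chemistry. The ring A endgame would be safer than the chosen one, which has to distinguish the C6 from the C7 methoxy.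
- Weak points: ketone A9, needed for A8, cannot be made by direct acylation, because the matching phenol is acylated para and not meta to its hydroxyl. The phenoxenium ion can be intercepted at the methoxy-bearing ortho carbons. The enol and the trialkoxy ring B oxidise at comparable potentials, and the product phenol A7 is itself oxidisable. There is no close precedent on this substrate class, so the key step would be method development.
- Comparison: the chosen plan accepts a less certain final demethylation in exchange for a key step inside established reactivity and for short fragment syntheses.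

Key step: step 6

## Route

Step 1
Reactants: 1 3,4,5-trimethoxyphenol
Product: 2 1-(6-hydroxy-2,3,4-trimethoxyphenyl)ethan-1-one
Conditions: AcOH, BF3·OEt2 (promoter), 90 °C; then aq. NaOAc
Reagents that add atoms: acetic acid, CC(=O)O
Why: Friedel–Crafts C-acetylation of an electron-rich phenol (O-acetate formation and Fries-type shift belong to the same manifold); the two ortho positions of the symmetrical phenol are equivalent, so one ketone should form, and chelation of the o-hydroxy ketone to boron deactivates the ring toward a second acylation.

Step 2
Reactants: 2 1-(6-hydroxy-2,3,4-trimethoxyphenyl)ethan-1-one; 3 ethyl 2,2-diethoxyacetate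
Product: 4 4,4-diethoxy-1-(6-hydroxy-2,3,4-trimethoxyphenyl)butane-1,3-dione
Conditions: NaH (4 equiv), THF, 0 °C → reflux; then cold 1 M HCl to pH 5
Reagents that add atoms: none
Why: Crossed Claisen condensation: the phenoxide–enolate dianion of 2 attacks the ester carbonyl of 3, whose acetal carbon is a poor carbon acid, and deprotonation of the 1,3-diketone by excess hydride drives the equilibrium. The acetal is stable to base and to a brief cold, weakly acidic quench.

Step 3
Reactants: 4 4,4-diethoxy-1-(6-hydroxy-2,3,4-trimethoxyphenyl)butane-1,3-dione
Product: 6 5,6,7-trimethoxy-4-oxo-4H-chromene-2-carbaldehyde, via 2-(diethoxymethyl)-5,6,7-trimethoxychromen-4-one 5 (not isolated)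
Conditions: AcOH, conc. HCl (cat.), 70 °C; then 2 M HCl, 70 °C
Reagents that add atoms: water, O
Why: Acid-catalysed cyclodehydration of an o-hydroxyaryl 1,3-diketone (the phenol oxygen adds to the side-chain carbonyl to form O1–C2 and water is lost to give pyranone 5), followed by ordinary acetal hydrolysis. Aqueous HCl at this temperature should not cleave aryl methyl ethers.

Step 4
Reactants: 6 5,6,7-trimethoxy-4-oxo-4H-chromene-2-carbaldehyde
Product: 7 2-ethynyl-5,6,7-trimethoxychromen-4-one
Conditions: Me3SiCHN2, LDA, THF, −78 °C; then 6 (dried azeotropically), −78 °C → rt; aq. NH4Cl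
Reagents that add atoms: (trimethylsilyl)diazomethane, C[Si](C)(C)C=[N+]=[N-]
Why: Colvin rearrangement: the lithiated silyl diazomethane adds to the aldehyde, Peterson-type loss of lithium trimethylsilanolate gives a diazoalkene, N2 leaves and the alkylidene carbene rearranges by 1,2-hydrogen shift to the terminal alkyne. At −78 °C the aldehyde is far more electrophilic than the vinylogous ester carbonyl C4, and no alcohol or alkoxide is present that could add to the pyranone or to the activated alkyne.

Step 5
Reactants: 8 tert-butyl vinyl ether; 9 chromium hexacarbonyl
Product: 12 pentacarbonyl[(1-tert-butoxyethenyl)(methoxy)methylidene]chromium, via 1-(tert-butoxy)ethenyllithium 10 (not isolated), via lithium acylchromate 11 (not isolated)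
Conditions: t-BuLi, THF, −78 → 0 °C; Cr(CO)6, THF, 0 °C → rt; then Me3OBF4, CH2Cl2, 0 °C
Reagents that add atoms: trimethyloxonium tetrafluoroborate, C[O+](C)C.F[B-](F)(F)F
Why: α-Deprotonation of an alkyl vinyl ether with t-BuLi (as for ethyl vinyl ether) followed by the Fischer carbene synthesis: the vinyllithium adds to a CO ligand of Cr(CO)6 and the acylchromate is O-methylated by the Meerwein salt. The α-alkoxy substituent should suppress the polymerisation typical of unsubstituted vinylcarbene complexes, as in the isopropenyl and dihydropyranyl analogues.

Step 6
Reactants: 12 pentacarbonyl[(1-tert-butoxyethenyl)(methoxy)methylidene]chromium; 7 2-ethynyl-5,6,7-trimethoxychromen-4-one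
Product: 14 2-[4-(tert-butoxy)-2-hydroxy-5-methoxyphenyl]-5,6,7-trimethoxychromen-4-one, via ring-B-bound tricarbonylchromium complex 13 (not isolated)
Conditions: 12 (1.5 equiv), THF, 50 °C, Ar, slow addition of 7; then air, EtOAc, rt
Reagents that add atoms: none
Why: This is a Dötz benzannulation of an alkenyl(methoxy)carbene chromium complex with a terminal alkyne; the closest known cases are the isopropenyl and the cyclic 2-alkoxyvinyl (dihydropyranyl) carbene complexes. Thermal loss of one CO ligand opens a coordination site, alkyne 7 binds and inserts into the chromium–carbene bond to form C5'–C6', giving a vinylcarbene intermediate with the chromonyl group on the carbon bound to chromium. CO insertion at that carbon forms C1'–C2' and a chromium-bound dienylketene. Ring B closes by six-electron electrocyclisation of the dienylketene, ketene carbon to the vinyl CH2 (C2'–C3', a six-membered carbocycle), and tautomerisation of the cyclohexadienone gives the 4-methoxyphenol as complex 13, which air demetalates to 14. No stereocentre is formed. The selectivity needed is regiochemical: the chromonyl-bearing carbon must end beside the CO-derived C2', and the steric rule for terminal alkynes secures this, because the larger alkyne substituent is placed remote from the carbene substituents and hydrogen is the smallest possible competitor. CO insertion is favoured over cyclopentannulation, furan or cyclobutenone formation by the alkenyl (not aryl) carbene, the methoxy donor, the coordinating ether solvent and the moderate temperature; slow addition of 7 to excess 12 limits double alkyne uptake and self-reaction of the electron-poor alkyne. The three ring B oxygens leave the step in three different states: free at C2', tert-butyl at C4', methyl at C5'.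

Step 7
Reactants: 14 2-[4-(tert-butoxy)-2-hydroxy-5-methoxyphenyl]-5,6,7-trimethoxychromen-4-one
Product: 15 2-[4-(tert-butoxy)-2,5-dimethoxyphenyl]-5,6,7-trimethoxychromen-4-one
Conditions: MeI, K2CO3, acetone, reflux
Reagents that add atoms: iodomethane, CI
Why: Williamson ether synthesis on the only free phenol; K2CO3 in acetone is too weak and non-nucleophilic to open the pyranone, and the tert-butyl ether is inert to base.

Step 8
Reactants: 15 2-[4-(tert-butoxy)-2,5-dimethoxyphenyl]-5,6,7-trimethoxychromen-4-one
Product: 16 5,6-dihydroxy-2-(4-hydroxy-2,5-dimethoxyphenyl)-7-methoxy-4H-chromen-4-one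
Conditions: AlBr3 (8 equiv), MeCN, 0 °C → rt, Ar; then 2 M HCl, 60 °C
Reagents that add atoms: none
Why: Chelation-controlled Lewis acid dealkylation of a polymethoxyflavone: aluminium bound to the C4 carbonyl activates the peri C5 methyl for SN2 attack by bromide, and the resulting O5–Al chelate then activates the C6 methoxy, which is flanked on both sides, twisted out of plane and therefore the most basic remaining ether oxygen. The tert-butyl ether ionises at once and its cation is taken up by bromide or the nitrile solvent, so ring alkylation is not expected. The C7, C2' and C5' methoxy groups are in-plane and not chelated to the carbonyl; the acidic, non-oxidising work-up protects the 5,6-dihydroxy unit.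

## Compound list

1 | 3,4,5-trimethoxyphenol | COc1cc(O)cc(OC)c1OC | starting material
2 | 1-(6-hydroxy-2,3,4-trimethoxyphenyl)ethan-1-one | CC(=O)c1c(O)cc(OC)c(OC)c1OC | intermediate
3 | ethyl 2,2-diethoxyacetate | CCOC(=O)C(OCC)OCC | starting material
4 | 4,4-diethoxy-1-(6-hydroxy-2,3,4-trimethoxyphenyl)butane-1,3-dione (drawn as the diketone; the chelated enol is expected) | CCOC(OCC)C(=O)CC(=O)c1c(O)cc(OC)c(OC)c1OC | intermediate
5 | 2-(diethoxymethyl)-5,6,7-trimethoxychromen-4-one | CCOC(OCC)c1cc(=O)c2c(OC)c(OC)c(OC)cc2o1 | intermediate
6 | 5,6,7-trimethoxy-4-oxo-4H-chromene-2-carbaldehyde | O=Cc1cc(=O)c2c(OC)c(OC)c(OC)cc2o1 | intermediate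
7 | 2-ethynyl-5,6,7-trimethoxychromen-4-one | C#Cc1cc(=O)c2c(OC)c(OC)c(OC)cc2o1 | intermediate
8 | tert-butyl vinyl ether | C=COC(C)(C)C | starting material
9 | chromium hexacarbonyl | O=C=[Cr](=C=O)(=C=O)(=C=O)(=C=O)=C=O | starting material
10 | 1-(tert-butoxy)ethenyllithium | [Li]C(=C)OC(C)(C)C | intermediate
11 | lithium pentacarbonyl[2-(tert-butoxy)-1-oxidoprop-2-en-1-ylidene]chromate | [Li+].[O-]C(C(=C)OC(C)(C)C)=[Cr](=C=O)(=C=O)(=C=O)(=C=O)=C=O | intermediate
12 | pentacarbonyl[(1-tert-butoxyethenyl)(methoxy)methylidene]chromium | COC(C(=C)OC(C)(C)C)=[Cr](=C=O)(=C=O)(=C=O)(=C=O)=C=O | intermediate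
13 | tricarbonylchromium complex of 14, Cr(CO)3 bound η6 to ring B (the two parts are written side by side) | COc1cc(-c2cc(=O)c3c(OC)c(OC)c(OC)cc3o2)c(O)cc1OC(C)(C)C.O=C=[Cr](=C=O)=C=O | intermediate
14 | 2-[4-(tert-butoxy)-2-hydroxy-5-methoxyphenyl]-5,6,7-trimethoxychromen-4-one | COc1cc(-c2cc(=O)c3c(OC)c(OC)c(OC)cc3o2)c(O)cc1OC(C)(C)C | intermediate
15 | 2-[4-(tert-butoxy)-2,5-dimethoxyphenyl]-5,6,7-trimethoxychromen-4-one | COc1cc(-c2cc(=O)c3c(OC)c(OC)c(OC)cc3o2)c(OC)cc1OC(C)(C)C | intermediate
16 | 5,6-dihydroxy-2-(4-hydroxy-2,5-dimethoxyphenyl)-7-methoxy-4H-chromen-4-one | COc1cc(-c2cc(=O)c3c(O)c(O)c(OC)cc3o2)c(OC)cc1O | target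

## Step count and risks

Total step count: 8. Longest linear sequence: 7 steps (steps 1 to 4, then 6 to 8, from 1 to 16). The carbene branch is a single step (step 5) and joins at step 6.

**Step 6 (key step).**
- What may go wrong: slow insertion of the electron-poor, conjugated alkyne; diversion of the vinylcarbene intermediate before CO insertion (cyclopentannulation, furan formation); four-electron closure of the vinylketene to a cyclobutenone; uptake of a second alkyne; oligomerisation of 7; conjugate addition of the liberated phenol to unreacted 7.
- Fallback, setting out from 12 and returning at 15: the benzannulation is kept but moved to an unconjugated alkyne, and ring C is built afterwards. Carbene 12 and 3,3-diethoxyprop-1-yne under the conditions of step 6 should give the tricarbonylchromium complex of the acetal phenol F1. Air releases 5-(tert-butoxy)-2-(diethoxymethyl)-4-methoxyphenol F2. Oxalic acid on wet silica hydrolyses the acetal to 4-(tert-butoxy)-2-hydroxy-5-methoxybenzaldehyde F3. MeI and K2CO3 give 4-(tert-butoxy)-2,5-dimethoxybenzaldehyde F4. Claisen–Schmidt condensation of F4 with ketone 2 (KOH, EtOH) gives (E)-3-[4-(tert-butoxy)-2,5-dimethoxyphenyl]-1-(6-hydroxy-2,3,4-trimethoxyphenyl)prop-2-en-1-one F5. Oxidative cyclisation of this 2'-hydroxychalcone with catalytic I2 in DMSO at 110 °C closes ring C and gives 15.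

**Step 8.**
- What may go wrong: loss of selectivity between neighbouring ethers. This covers over-demethylation at C7 or at C5' once O6 and O4' are bound to aluminium, arrest at the 5-hydroxy-6,7-dimethoxy stage, tert-butylation of an electron-rich ring position by the departing cation, and oxidation of the catechol during work-up.
- Fallback, setting out from 15 and returning at 16: the three unmaskings are separated, and O4' is kept as an ester while ring A is demethylated, because an acyl oxygen is a poor ligand for aluminium and cannot direct cleavage of the C5' ether. TFA in CH2Cl2 at 0 °C removes only the tert-butyl group and gives 2-(4-hydroxy-2,5-dimethoxyphenyl)-5,6,7-trimethoxychromen-4-one F6. Ac2O in pyridine gives 2,5-dimethoxy-4-(5,6,7-trimethoxy-4-oxo-4H-chromen-2-yl)phenyl acetate F7. AlBr3 in MeCN then acts on ring A alone and gives 4-(5,6-dihydroxy-7-methoxy-4-oxo-4H-chromen-2-yl)-2,5-dimethoxyphenyl acetate F8. Warm methanolic HCl cleaves the acetate of F8 to 16.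

**Step 4.**
- What may go wrong: competing addition of the lithiated diazo reagent, or of the product acetylide, to C2 of the pyranone with ring opening; incomplete reaction if the aldehyde is present as its hydrate; base-induced degradation of the activated alkyne on warming.
- Fallback, setting out from 6 and returning at 7: a Corey–Fuchs sequence replaces the diazo chemistry. CBr4 and PPh3 in CH2Cl2 at 0 °C convert 6 into 2-(2,2-dibromoethenyl)-5,6,7-trimethoxychromen-4-one F9 under neutral conditions. n-BuLi (2.1 equiv) in THF at −78 °C then effects bromine–lithium exchange and rearrangement to the acetylide, which a cold NH4Cl quench protonates to 7. Halogen–metal exchange at this temperature should outpace addition to the vinylogous ester.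

**Step 5.**
- What may go wrong: incomplete α-lithiation of the hindered ether; acid-triggered loss of isobutene from the tert-butyl enol ether during O-methylation; decomposition of the α-alkoxyvinyl carbene on handling.
- Fallback, setting out from 9 and returning at 16: the oxygen mask is changed to a secondary alkyl group, which is less hindered and cannot ionise as easily, and which aluminium and boron halides still cleave in preference to methyl. Isopropyl vinyl ether and t-BuLi give 1-(propan-2-yloxy)ethenyllithium F10. Addition to 9 gives the lithium acylchromate F11. Me3OBF4 gives pentacarbonyl[(methoxy)(1-propan-2-yloxyethenyl)methylidene]chromium F12. Benzannulation of F12 with 7 under the conditions of step 6 gives the tricarbonylchromium complex F13, and in air 2-(2-hydroxy-5-methoxy-4-propan-2-yloxyphenyl)-5,6,7-trimethoxychromen-4-one F14. Methylation as in step 7 gives 2-(2,5-dimethoxy-4-propan-2-yloxyphenyl)-5,6,7-trimethoxychromen-4-one F15. The conditions of step 8 then remove the isopropyl group together with the C5 and C6 methyl groups and give 16.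

## Further compounds

F1 | step 6 | tricarbonylchromium complex of F2, Cr(CO)3 bound η6 to the arene (the two parts are written side by side) | CCOC(OCC)c1cc(OC)c(OC(C)(C)C)cc1O.O=C=[Cr](=C=O)=C=O
F2 | step 6 | 5-(tert-butoxy)-2-(diethoxymethyl)-4-methoxyphenol | CCOC(OCC)c1cc(OC)c(OC(C)(C)C)cc1O
F3 | step 6 | 4-(tert-butoxy)-2-hydroxy-5-methoxybenzaldehyde | O=Cc1cc(OC)c(OC(C)(C)C)cc1O
F4 | step 6 | 4-(tert-butoxy)-2,5-dimethoxybenzaldehyde | O=Cc1cc(OC)c(OC(C)(C)C)cc1OC
F5 | step 6 | (E)-3-[4-(tert-butoxy)-2,5-dimethoxyphenyl]-1-(6-hydroxy-2,3,4-trimethoxyphenyl)prop-2-en-1-one | COc1cc(/C=C/C(=O)c2c(O)cc(OC)c(OC)c2OC)c(OC)cc1OC(C)(C)C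
F6 | step 8 | 2-(4-hydroxy-2,5-dimethoxyphenyl)-5,6,7-trimethoxychromen-4-one | COc1cc(-c2cc(=O)c3c(OC)c(OC)c(OC)cc3o2)c(OC)cc1O
F7 | step 8 | 2,5-dimethoxy-4-(5,6,7-trimethoxy-4-oxo-4H-chromen-2-yl)phenyl acetate | COc1cc(-c2cc(=O)c3c(OC)c(OC)c(OC)cc3o2)c(OC)cc1OC(C)=O
F8 | step 8 | 4-(5,6-dihydroxy-7-methoxy-4-oxo-4H-chromen-2-yl)-2,5-dimethoxyphenyl acetate | COc1cc(-c2cc(=O)c3c(O)c(O)c(OC)cc3o2)c(OC)cc1OC(C)=O
F9 | step 4 | 2-(2,2-dibromoethenyl)-5,6,7-trimethoxychromen-4-one | BrC(Br)=Cc1cc(=O)c2c(OC)c(OC)c(OC)cc2o1
F10 | step 5 | 1-(propan-2-yloxy)ethenyllithium | [Li]C(=C)OC(C)C
F11 | step 5 | lithium pentacarbonyl[1-oxido-2-(propan-2-yloxy)prop-2-en-1-ylidene]chromate | [Li+].[O-]C(C(=C)OC(C)C)=[Cr](=C=O)(=C=O)(=C=O)(=C=O)=C=O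
F12 | step 5 | pentacarbonyl[(methoxy)(1-propan-2-yloxyethenyl)methylidene]chromium | COC(C(=C)OC(C)C)=[Cr](=C=O)(=C=O)(=C=O)(=C=O)=C=O
F13 | step 5 | tricarbonylchromium complex of F14, Cr(CO)3 bound η6 to ring B (the two parts are written side by side) | COc1cc(-c2cc(=O)c3c(OC)c(OC)c(OC)cc3o2)c(O)cc1OC(C)C.O=C=[Cr](=C=O)=C=O
F14 | step 5 | 2-(2-hydroxy-5-methoxy-4-propan-2-yloxyphenyl)-5,6,7-trimethoxychromen-4-one | COc1cc(-c2cc(=O)c3c(OC)c(OC)c(OC)cc3o2)c(O)cc1OC(C)C
F15 | step 5 | 2-(2,5-dimethoxy-4-propan-2-yloxyphenyl)-5,6,7-trimethoxychromen-4-one | COc1cc(-c2cc(=O)c3c(OC)c(OC)c(OC)cc3o2)c(OC)cc1OC(C)C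
A1 | alternative 1 | 2-[4-(benzyloxy)-2,5-dimethoxyphenyl]-5-hydroxy-6,7-dimethoxychromen-4-one | COc1cc(-c2cc(=O)c3c(O)c(OC)c(OC)cc3o2)c(OC)cc1OCc1ccccc1
A2 | alternative 1 | 2-[4-(benzyloxy)-2,5-dimethoxyphenyl]-6-(tributylstannyl)-4H-pyran-4-one | CCCC[Sn](CCCC)(CCCC)c1cc(=O)cc(-c2cc(OC)c(OCc3ccccc3)cc2OC)o1
A3 | alternative 1 | 4-chloro-2,3-dimethoxycyclobut-2-en-1-one | COC1=C(OC)C(Cl)C1=O
A4 | alternative 2 | 2-[4-(benzyloxy)-2,5-dimethoxyphenyl]-5,6,7-trimethoxychromen-4-one | COc1cc(-c2cc(=O)c3c(OC)c(OC)c(OC)cc3o2)c(OC)cc1OCc1ccccc1
A5 | alternative 2 | 3,4,5-trimethoxy-2-(trimethylsilyl)phenyl trifluoromethanesulfonate | COc1cc(OS(=O)(=O)C(F)(F)F)c([Si](C)(C)C)c(OC)c1OC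
A6 | alternative 2 | 3-[4-(benzyloxy)-2,5-dimethoxyphenyl]prop-2-ynoic acid | COc1cc(C#CC(=O)O)c(OC)cc1OCc1ccccc1
A7 | alternative 3 | 2-[4-(benzyloxy)-2,5-dimethoxyphenyl]-6-hydroxy-5,7-dimethoxychromen-4-one | COc1cc(-c2cc(=O)c3c(OC)c(O)c(OC)cc3o2)c(OC)cc1OCc1ccccc1
A8 | alternative 3 | 1-[4-(benzyloxy)-2,5-dimethoxyphenyl]-3-(3-hydroxy-2,4-dimethoxyphenyl)propane-1,3-dione | COc1cc(C(=O)CC(=O)c2ccc(OC)c(O)c2OC)c(OC)cc1OCc1ccccc1
A9 | alternative 3 | 1-(3-hydroxy-2,4-dimethoxyphenyl)ethan-1-one | CC(=O)c1ccc(OC)c(O)c1OC
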